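**Strategy**

Everything rests on cutting the C2–C3 bond of ring C. C2 bears both O1 and ring B, so in an O1-benzyl ether of ring A its two enantiotopic C–H bonds are hydridic and within reach of a carbenoid raised at C3 from a diazomethyl ketone on C4a. One rhodium-catalysed C–H insertion thus forms C2–C3, closes ring C and sets C2 without passing through a chalcone. The precursor is a fully substituted ring A: diazoacetyl at C4a, TIPS ethers on O5 and O7, methoxy at C6, prenyl at C8 and a 2,5-bis(TBS-oxy)benzyl ether on O1. Hydroxylation of the ketone enolate then sets C3 trans to ring B, and buffered fluoride frees the four phenols.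

Key step: step 11

**Remarks on the design (assumptions, one line each)**

- Flavanone numbering is used: O1, C2, C3, C4 (C=O), C4a, C5–C8, C8a for rings C and A; primed numbers for ring B. The target is (2R,3R), trans; the 3-deoxy flavanone with the same spatial arrangement at C2 is (2S).
- O5 and O7 carry TIPS, not TBS. Both are ortho or para to the C4 carbonyl, where TBS aryl ethers are base-labile, and O5 sits next to the C4 oxygen, where a TBS group could shift onto the enolate oxygen in step 12. Ring B keeps the smaller TBS groups so that the C2–H bonds stay accessible.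
- O1–C2 is made by Mitsunobu coupling with the benzylic alcohol, which avoids an ortho-silyloxybenzyl bromide (prone to quinone methide formation) and carbonate bases.
- The acid chloride is made under neutral conditions, and the final fluoride is buffered with AcOH, because the free flavanonol opens at O1–C2 in base and the hydroquinone ring B oxidises easily.
- Ring A is built from 2-methoxyresorcinol by C–H borylation and oxidation, which is shorter than degrading a benzoate to the phenol.
- tert-Butyl 2-methylbut-3-en-2-yl carbonate (5) is taken as a catalogue reagent; otherwise it is one step from 2-methylbut-3-en-2-ol and Boc2O.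
- The route is written for the enantiomer of Rh2(PTTL)4 that selects the pro-S C2–H bond.

**Route**

Step 1
Reactants: 1 2-methoxybenzene-1,3-diol
Product: 2 2-methoxy-1,3-bis(triisopropylsilyloxy)benzene
Conditions: TIPSCl (2.4 equiv), imidazole (5 equiv), DMF, rt → 50 °C
Reagents that add atoms: chlorotriisopropylsilane (TIPSCl), CC(C)[Si](Cl)(C(C)C)C(C)C
Why: Imidazole-promoted O-silylation of both phenols should give the bis-silyl ether, since nothing else in 1 can react.

Step 2
Reactants: 2 2-methoxy-1,3-bis(triisopropylsilyloxy)benzene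
Product: 4 4-methoxy-3,5-bis(triisopropylsilyloxy)phenol, via aryl pinacol boronate 3 (not isolated)
Conditions: [Ir(OMe)(cod)]2 (1.5 mol %), 4,4'-di-tert-butyl-2,2'-bipyridine (3 mol %), B2pin2 (1.0 equiv), cyclohexane, 80 °C; then 30% H2O2, 1 M NaOH, THF, 0 °C
Reagents that add atoms: hydrogen peroxide, OO (phenol oxygen); bis(pinacolato)diboron, CC1(C)OB(OC1(C)C)B1OC(C)(C)C(C)(C)O1 (boryl group of 3 only)
Why: Sterically governed iridium-catalysed aromatic C–H borylation can only reach the C–H flanked by two hydrogens (para to OMe), and peroxide oxidation of the C–B bond at the same carbon gives the phenol in a one-pot borylation–oxidation.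

Step 3
Reactants: 4 4-methoxy-3,5-bis(triisopropylsilyloxy)phenol; 5 tert-butyl 2-methylbut-3-en-2-yl carbonate
Product: 6 2-methoxy-5-(2-methylbut-3-en-2-yloxy)-1,3-bis(triisopropylsilyloxy)benzene
Conditions: Pd(PPh3)4 (3 mol %), THF, 0 °C → rt
Reagents that add atoms: none
Why: In this Tsuji–Trost O-allylation the zerovalent palladium catalyst ionises 5 with loss of CO2, and the phenoxide attacks the more substituted end of the 1,1-dimethylallyl palladium complex to give the tertiary aryl ether under kinetic control.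

Step 4
Reactants: 6 2-methoxy-5-(2-methylbut-3-en-2-yloxy)-1,3-bis(triisopropylsilyloxy)benzene
Product: 8 4-methoxy-2-(3-methylbut-2-enyl)-3,5-bis(triisopropylsilyloxy)phenol, via ortho-dienone 7 (not isolated)
Conditions: PhNEt2, 130 °C
Reagents that add atoms: none
Why: The aromatic Claisen rearrangement, accelerated by the gem-dimethyl group, transfers the allyl unit with transposition to one of the two equivalent ortho carbons, and tautomerisation of the dienone leaves the linear prenyl group at the future C8.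

Step 5
Reactants: 8 4-methoxy-2-(3-methylbut-2-enyl)-3,5-bis(triisopropylsilyloxy)phenol
Product: 10 2-hydroxy-5-methoxy-3-(3-methylbut-2-enyl)-4,6-bis(triisopropylsilyloxy)benzaldehyde, via hydroxymethyl phenol 9 (not isolated)
Conditions: MgCl2 (3 equiv), Et3N (6 equiv), (CH2O)n (8 equiv), MeCN, 80 °C
Reagents that add atoms: paraformaldehyde (reacting as formaldehyde), C=O
Why: In this magnesium phenoxide-directed ortho-formylation (Casnati–Skattebøl) formaldehyde is delivered to the only free ring carbon, which is ortho to OH, and the hydroxymethyl intermediate is oxidised in the flask by hydride transfer to a second formaldehyde.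

Step 6
Reactants: 11 2,5-dihydroxybenzaldehyde
Product: 12 2,5-bis(tert-butyldimethylsilyloxy)benzaldehyde
Conditions: TBSCl (2.4 equiv), imidazole (5 equiv), DMF, rt
Reagents that add atoms: tert-butylchlorodimethylsilane (TBSCl), CC(C)(C)[Si](C)(C)Cl
Why: Standard imidazole-promoted silylation should protect both phenols, the hydrogen-bonded 2-OH reacting more slowly.

Step 7
Reactants: 12 2,5-bis(tert-butyldimethylsilyloxy)benzaldehyde
Product: 13 [2,5-bis(tert-butyldimethylsilyloxy)phenyl]methanol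
Conditions: NaBH4, THF/MeOH (4:1), −10 °C; AcOH quench
Reagents that add atoms: none
Why: Borohydride reduction touches only the aldehyde, and the low temperature with an acidic quench should keep the ortho silyl group from moving to the new alkoxide.

Step 8
Reactants: 10 2-hydroxy-5-methoxy-3-(3-methylbut-2-enyl)-4,6-bis(triisopropylsilyloxy)benzaldehyde; 13 [2,5-bis(tert-butyldimethylsilyloxy)phenyl]methanol
Product: 14 2-{[2,5-bis(tert-butyldimethylsilyloxy)phenyl]methoxy}-5-methoxy-3-(3-methylbut-2-enyl)-4,6-bis(triisopropylsilyloxy)benzaldehyde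
Conditions: PPh3, DIAD, THF, 0 °C → rt
Reagents that add atoms: none
Why: In this Mitsunobu etherification the acidic, hydrogen-bonded phenol of 10 displaces the activated primary benzylic oxygen of 13; ring A has no free ring carbon, so only O-alkylation is possible, and the neutral conditions spare all four silyl ethers.

Step 9
Reactants: 14 2-{[2,5-bis(tert-butyldimethylsilyloxy)phenyl]methoxy}-5-methoxy-3-(3-methylbut-2-enyl)-4,6-bis(triisopropylsilyloxy)benzaldehyde
Product: 15 2-{[2,5-bis(tert-butyldimethylsilyloxy)phenyl]methoxy}-5-methoxy-3-(3-methylbut-2-enyl)-4,6-bis(triisopropylsilyloxy)benzoic acid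
Conditions: NaClO2, NaH2PO4, 2-methyl-2-butene (20 equiv), t-BuOH/THF/H2O, 0 °C → rt
Reagents that add atoms: sodium chlorite, [Na+].[O-]Cl=O
Why: Pinnick oxidation converts the hindered aldehyde to the acid at about pH 4, with excess 2-methyl-2-butene taking up the hypochlorite before it can reach the prenyl alkene or the electron-rich rings.

Step 10
Reactants: 15 2-{[2,5-bis(tert-butyldimethylsilyloxy)phenyl]methoxy}-5-methoxy-3-(3-methylbut-2-enyl)-4,6-bis(triisopropylsilyloxy)benzoic acid
Product: 17 1-[2-{[2,5-bis(tert-butyldimethylsilyloxy)phenyl]methoxy}-5-methoxy-3-(3-methylbut-2-enyl)-4,6-bis(triisopropylsilyloxy)phenyl]-2-diazoethan-1-one, via acyl chloride 16 (not isolated)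
Conditions: 1-chloro-N,N,2-trimethylprop-1-en-1-amine (1.2 equiv), CH2Cl2, 0 °C → rt; then CH2N2 (4 equiv), Et2O, 0 °C
Reagents that add atoms: diazomethane, C=[N+]=[N-]; 1-chloro-N,N,2-trimethylprop-1-en-1-amine, CC(C)=C(Cl)N(C)C (chlorine of 16 only)
Why: Ghosez's reagent forms the acid chloride without free HCl, and C-acylation of the small nucleophile diazomethane (as in the first stage of an Arndt–Eistert sequence) gives the diazomethyl ketone, the excess diazomethane removing the HCl released.

Step 11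
Reactants: 17 1-[2-{[2,5-bis(tert-butyldimethylsilyloxy)phenyl]methoxy}-5-methoxy-3-(3-methylbut-2-enyl)-4,6-bis(triisopropylsilyloxy)phenyl]-2-diazoethan-1-one
Product: 18 (2S)-2-[2,5-bis(tert-butyldimethylsilyloxy)phenyl]-6-methoxy-8-(3-methylbut-2-enyl)-5,7-bis(triisopropylsilyloxy)-2,3-dihydro-4H-chromen-4-one
Conditions: Rh2(PTTL)4 = dirhodium tetrakis(N-phthaloyl-tert-leucinate) (2 mol %, the enantiomer that gives the (2S) product), CH2Cl2, 4 Å sieves, 0 °C → rt, 17 added over 4 h to 0.01 M
Reagents that add atoms: none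
Why: The dirhodium carboxylate expels N2 from 17 to give an electrophilic carbenoid of divalent rhodium at C3, which takes up one of the two enantiotopic O1–CH2–aryl C–H bonds in a concerted three-centre insertion with retention at C2. The closest known reaction type is the dirhodium carboxylate-catalysed intramolecular C–H insertion of 2-alkoxyaryl diazomethyl ketones next to the ether oxygen, which gives 2-substituted chroman-4-ones. Ring C closes as a 1,6-insertion, the C3–C2 bond forming through a six-membered half-chair transition state with ring B pseudo-equatorial. C2 is set by the catalyst alone: in the chosen enantiomer, the phthalimide walls of the tert-leucinate ligands are expected to single out the pro-S hydrogen, giving (2S). The step needs insertion to outrun oxonium ylide formation at O1 (which would lead to a 1,2-benzyl shift) and intermolecular attack on the prenyl alkene; the first is favoured by the electron-rich ring B, which makes the C2–H bonds strongly hydridic, by the crowding of O1 between the C8 prenyl group and the acyl group on C4a, and by a carboxylate rather than a copper catalyst, the second by slow addition at high dilution. Because C4a and C8 are meta, the carbenoid cannot reach the alkene within the molecule, and the TIPS group on O5 offers no C–H bond within reach.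

Step 12
Reactants: 18 (2S)-2-[2,5-bis(tert-butyldimethylsilyloxy)phenyl]-6-methoxy-8-(3-methylbut-2-enyl)-5,7-bis(triisopropylsilyloxy)-2,3-dihydro-4H-chromen-4-one
Product: 20 (2R,3R)-2-[2,5-bis(tert-butyldimethylsilyloxy)phenyl]-3-hydroxy-6-methoxy-8-(3-methylbut-2-enyl)-5,7-bis(triisopropylsilyloxy)-2,3-dihydro-4H-chromen-4-one, via potassium enolate 19 (not isolated)
Conditions: KN(SiMe3)2 (1.1 equiv), THF, −78 °C, 20 min; then trans-2-(phenylsulfonyl)-3-phenyloxaziridine (1.3 equiv), −78 °C; AcOH, −78 °C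
Reagents that add atoms: trans-2-(phenylsulfonyl)-3-phenyloxaziridine, O=S(=O)(c1ccccc1)N1OC1c1ccccc1
Why: In this Davis enolate hydroxylation the oxaziridine transfers oxygen to C3 on the enolate face opposite ring B at C2 (substrate control), giving the trans (2R,3R) arrangement, which is also the more stable diequatorial one; at −78 °C the enolate should be too short-lived to expel the O1 phenoxide, and the oxaziridine leaves the prenyl alkene alone.

Step 13
Reactants: 20 (2R,3R)-2-[2,5-bis(tert-butyldimethylsilyloxy)phenyl]-3-hydroxy-6-methoxy-8-(3-methylbut-2-enyl)-5,7-bis(triisopropylsilyloxy)-2,3-dihydro-4H-chromen-4-one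
Product: 21 (2R,3R)-2-(2,5-dihydroxyphenyl)-3,5,7-trihydroxy-6-methoxy-8-(3-methylbut-2-enyl)-2,3-dihydro-4H-chromen-4-one
Conditions: Bu4NF (6 equiv), AcOH (6 equiv), THF, 0 °C → rt, under argon
Reagents that add atoms: none
Why: Fluoride-induced desilylation cleaves all four aryl silyl ethers, and the acetic acid buffer should prevent base-induced opening of ring C (loss of C2), C3 epimerisation and air oxidation of the hydroquinone, while being too weak an acid to cyclise the prenyl group onto O7.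

**Compound list**

1 | 2-methoxybenzene-1,3-diol (2-methoxyresorcinol) | COc1c(O)cccc1O | starting material
2 | 2-methoxy-1,3-bis(triisopropylsilyloxy)benzene | COc1c(O[Si](C(C)C)(C(C)C)C(C)C)cccc1O[Si](C(C)C)(C(C)C)C(C)C | intermediate
3 | 2-[4-methoxy-3,5-bis(triisopropylsilyloxy)phenyl]-4,4,5,5-tetramethyl-1,3,2-dioxaborolane | COc1c(O[Si](C(C)C)(C(C)C)C(C)C)cc(B2OC(C)(C)C(C)(C)O2)cc1O[Si](C(C)C)(C(C)C)C(C)C | intermediate (not isolated)
4 | 4-methoxy-3,5-bis(triisopropylsilyloxy)phenol | COc1c(O[Si](C(C)C)(C(C)C)C(C)C)cc(O)cc1O[Si](C(C)C)(C(C)C)C(C)C | intermediate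
5 | tert-butyl 2-methylbut-3-en-2-yl carbonate | CC(C)(C=C)OC(=O)OC(C)(C)C | starting material
6 | 2-methoxy-5-(2-methylbut-3-en-2-yloxy)-1,3-bis(triisopropylsilyloxy)benzene | COc1c(O[Si](C(C)C)(C(C)C)C(C)C)cc(OC(C)(C)C=C)cc1O[Si](C(C)C)(C(C)C)C(C)C | intermediate
7 | 4-methoxy-6-(3-methylbut-2-enyl)-3,5-bis(triisopropylsilyloxy)cyclohexa-2,4-dien-1-one (racemic) | O=C1C=C(O[Si](C(C)C)(C(C)C)C(C)C)C(OC)=C(O[Si](C(C)C)(C(C)C)C(C)C)C1CC=C(C)C | intermediate (not isolated)
8 | 4-methoxy-2-(3-methylbut-2-enyl)-3,5-bis(triisopropylsilyloxy)phenol | COc1c(O[Si](C(C)C)(C(C)C)C(C)C)cc(O)c(CC=C(C)C)c1O[Si](C(C)C)(C(C)C)C(C)C | intermediate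
9 | 2-(hydroxymethyl)-4-methoxy-6-(3-methylbut-2-enyl)-3,5-bis(triisopropylsilyloxy)phenol (present as its magnesium salt) | COc1c(O[Si](C(C)C)(C(C)C)C(C)C)c(CO)c(O)c(CC=C(C)C)c1O[Si](C(C)C)(C(C)C)C(C)C | intermediate (not isolated)
10 | 2-hydroxy-5-methoxy-3-(3-methylbut-2-enyl)-4,6-bis(triisopropylsilyloxy)benzaldehyde | COc1c(O[Si](C(C)C)(C(C)C)C(C)C)c(C=O)c(O)c(CC=C(C)C)c1O[Si](C(C)C)(C(C)C)C(C)C | intermediate
11 | 2,5-dihydroxybenzaldehyde | O=Cc1cc(O)ccc1O | starting material
12 | 2,5-bis(tert-butyldimethylsilyloxy)benzaldehyde | O=Cc1cc(O[Si](C)(C)C(C)(C)C)ccc1O[Si](C)(C)C(C)(C)C | intermediate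
13 | [2,5-bis(tert-butyldimethylsilyloxy)phenyl]methanol | OCc1cc(O[Si](C)(C)C(C)(C)C)ccc1O[Si](C)(C)C(C)(C)C | intermediate
14 | 2-{[2,5-bis(tert-butyldimethylsilyloxy)phenyl]methoxy}-5-methoxy-3-(3-methylbut-2-enyl)-4,6-bis(triisopropylsilyloxy)benzaldehyde | COc1c(O[Si](C(C)C)(C(C)C)C(C)C)c(C=O)c(OCc2cc(O[Si](C)(C)C(C)(C)C)ccc2O[Si](C)(C)C(C)(C)C)c(CC=C(C)C)c1O[Si](C(C)C)(C(C)C)C(C)C | intermediate
15 | 2-{[2,5-bis(tert-butyldimethylsilyloxy)phenyl]methoxy}-5-methoxy-3-(3-methylbut-2-enyl)-4,6-bis(triisopropylsilyloxy)benzoic acid | COc1c(O[Si](C(C)C)(C(C)C)C(C)C)c(C(=O)O)c(OCc2cc(O[Si](C)(C)C(C)(C)C)ccc2O[Si](C)(C)C(C)(C)C)c(CC=C(C)C)c1O[Si](C(C)C)(C(C)C)C(C)C | intermediate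
16 | 2-{[2,5-bis(tert-butyldimethylsilyloxy)phenyl]methoxy}-5-methoxy-3-(3-methylbut-2-enyl)-4,6-bis(triisopropylsilyloxy)benzoyl chloride | COc1c(O[Si](C(C)C)(C(C)C)C(C)C)c(C(=O)Cl)c(OCc2cc(O[Si](C)(C)C(C)(C)C)ccc2O[Si](C)(C)C(C)(C)C)c(CC=C(C)C)c1O[Si](C(C)C)(C(C)C)C(C)C | intermediate (not isolated)
17 | 1-[2-{[2,5-bis(tert-butyldimethylsilyloxy)phenyl]methoxy}-5-methoxy-3-(3-methylbut-2-enyl)-4,6-bis(triisopropylsilyloxy)phenyl]-2-diazoethan-1-one (key-step precursor) | COc1c(O[Si](C(C)C)(C(C)C)C(C)C)c(C(=O)C=[N+]=[N-])c(OCc2cc(O[Si](C)(C)C(C)(C)C)ccc2O[Si](C)(C)C(C)(C)C)c(CC=C(C)C)c1O[Si](C(C)C)(C(C)C)C(C)C | intermediate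
18 | (2S)-2-[2,5-bis(tert-butyldimethylsilyloxy)phenyl]-6-methoxy-8-(3-methylbut-2-enyl)-5,7-bis(triisopropylsilyloxy)-2,3-dihydro-4H-chromen-4-one (key-step product) | COc1c(O[Si](C(C)C)(C(C)C)C(C)C)c(CC=C(C)C)c2c(c1O[Si](C(C)C)(C(C)C)C(C)C)C(=O)C[C@@H](c1cc(O[Si](C)(C)C(C)(C)C)ccc1O[Si](C)(C)C(C)(C)C)O2 | intermediate
19 | potassium enolate of 18 (C3=C4–O−, 2S) | COc1c(O[Si](C(C)C)(C(C)C)C(C)C)c(CC=C(C)C)c2c(c1O[Si](C(C)C)(C(C)C)C(C)C)C([O-])=C[C@@H](c1cc(O[Si](C)(C)C(C)(C)C)ccc1O[Si](C)(C)C(C)(C)C)O2.[K+] | intermediate (not isolated)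
20 | (2R,3R)-2-[2,5-bis(tert-butyldimethylsilyloxy)phenyl]-3-hydroxy-6-methoxy-8-(3-methylbut-2-enyl)-5,7-bis(triisopropylsilyloxy)-2,3-dihydro-4H-chromen-4-one | COc1c(O[Si](C(C)C)(C(C)C)C(C)C)c(CC=C(C)C)c2c(c1O[Si](C(C)C)(C(C)C)C(C)C)C(=O)[C@H](O)[C@@H](c1cc(O[Si](C)(C)C(C)(C)C)ccc1O[Si](C)(C)C(C)(C)C)O2 | intermediate
21 | (2R,3R)-2-(2,5-dihydroxyphenyl)-3,5,7-trihydroxy-6-methoxy-8-(3-methylbut-2-enyl)-2,3-dihydro-4H-chromen-4-one | COc1c(O)c(CC=C(C)C)c2c(c1O)C(=O)[C@H](O)[C@@H](c1cc(O)ccc1O)O2 | target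

**Step count**

Total: 13 steps. Longest linear sequence: 11 steps (steps 1–5, then 8–13); steps 6–7 make the ring B alcohol.

**Steps most likely to fail**

1. Step 11. What may go wrong: the carbenoid may be captured by the O1 lone pair (oxonium ylide, then 1,2-shift of the electron-rich benzyl group) faster than it inserts, or the catalyst may not tell the two C2–H bonds apart. The fallback sets out from 10 and comes back at 18; it makes the O1–C2 bond last, by a Mitsunobu ring closure with inversion. Aldehyde 10 with MeMgBr (2.5 equiv, THF, −78 → 0 °C) should give the racemic 1-(2-hydroxyaryl)ethanol F1, which MnO2 (CH2Cl2, rt) should oxidise to the 2-hydroxyacetophenone F2. F2 is silylated in the flask (Me3SiCl, Et3N) to its aryl trimethylsilyl ether F3. F3 is converted into its diisopinocampheylboron enolate (Et3N, Et2O, −78 °C), using the enantiomer of B-chlorodiisopinocampheylborane that leads to the (3R)-aldol, and combined with aldehyde 12. Work-up with H2O2 at pH 7, which also removes the trimethylsilyl group, should give the (3R)-β-hydroxy ketone F4. PPh3 and DIAD (THF, 0 °C) should then close ring C by displacement of the benzylic hydroxyl by the C8a phenol with inversion, giving (2S)-18.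

2. Step 12. What may go wrong: the enolate may expel the O1 phenoxide (ring opening to the chalcone, which erases C2), take over the silyl group of O5, or be oxidised on the face syn to ring B. The fallback sets out from 18 and comes back at 20; it avoids a free enolate. Me3SiOTf and Et3N (CH2Cl2, 0 °C) should give the trimethylsilyl enol ether F5. 2-(Phenylsulfonyl)-3-(4-nitrophenyl)oxaziridine (CHCl3, 50 °C), which does not touch the prenyl alkene, should oxidise F5 anti to ring B in a Rubottom-type reaction to the 3-trimethylsilyloxy ketone F6. Citric acid in MeOH then removes the trimethylsilyl group to give 20.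

3. Step 10. What may go wrong: acylation of diazomethane at the doubly ortho-substituted acyl chloride may be slow, so that unreacted acid is methylated, or traces of HCl may damage the prenyl group or the silyl ethers. The fallback sets out from 14 and comes back at 17; it reaches the diazoketone by diazo transfer, without an acid chloride or diazomethane. MeMgBr (THF, −78 °C) should convert 14 into the secondary benzylic alcohol F7, and Dess–Martin periodinane with NaHCO3 (CH2Cl2, rt) should give the methyl ketone F8. LiN(SiMe3)2 followed by CF3CO2CH2CF3 (THF, −78 °C) gives the trifluoroacetyl ketone F9, which is not isolated. Methanesulfonyl azide, Et3N and water in MeCN (rt) then effect detrifluoroacetylative diazo transfer to 17.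

**Further compounds**

F1 | step 11 | 2-(1-hydroxyethyl)-4-methoxy-6-(3-methylbut-2-enyl)-3,5-bis(triisopropylsilyloxy)phenol (racemic) | COc1c(O[Si](C(C)C)(C(C)C)C(C)C)c(C(C)O)c(O)c(CC=C(C)C)c1O[Si](C(C)C)(C(C)C)C(C)C
F2 | step 11 | 1-[2-hydroxy-5-methoxy-3-(3-methylbut-2-enyl)-4,6-bis(triisopropylsilyloxy)phenyl]ethan-1-one | COc1c(O[Si](C(C)C)(C(C)C)C(C)C)c(C(C)=O)c(O)c(CC=C(C)C)c1O[Si](C(C)C)(C(C)C)C(C)C
F3 | step 11 | 1-[5-methoxy-3-(3-methylbut-2-enyl)-4,6-bis(triisopropylsilyloxy)-2-(trimethylsilyloxy)phenyl]ethan-1-one | COc1c(O[Si](C(C)C)(C(C)C)C(C)C)c(C(C)=O)c(O[Si](C)(C)C)c(CC=C(C)C)c1O[Si](C(C)C)(C(C)C)C(C)C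
F4 | step 11 | (3R)-3-[2,5-bis(tert-butyldimethylsilyloxy)phenyl]-3-hydroxy-1-[2-hydroxy-5-methoxy-3-(3-methylbut-2-enyl)-4,6-bis(triisopropylsilyloxy)phenyl]propan-1-one | COc1c(O[Si](C(C)C)(C(C)C)C(C)C)c(C(=O)C[C@@H](O)c2cc(O[Si](C)(C)C(C)(C)C)ccc2O[Si](C)(C)C(C)(C)C)c(O)c(CC=C(C)C)c1O[Si](C(C)C)(C(C)C)C(C)C
F5 | step 12 | (2S)-2-[2,5-bis(tert-butyldimethylsilyloxy)phenyl]-6-methoxy-8-(3-methylbut-2-enyl)-5,7-bis(triisopropylsilyloxy)-4-(trimethylsilyloxy)-2H-chromene | COc1c(O[Si](C(C)C)(C(C)C)C(C)C)c(CC=C(C)C)c2c(c1O[Si](C(C)C)(C(C)C)C(C)C)C(O[Si](C)(C)C)=C[C@@H](c1cc(O[Si](C)(C)C(C)(C)C)ccc1O[Si](C)(C)C(C)(C)C)O2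
F6 | step 12 | (2R,3R)-2-[2,5-bis(tert-butyldimethylsilyloxy)phenyl]-6-methoxy-8-(3-methylbut-2-enyl)-5,7-bis(triisopropylsilyloxy)-3-(trimethylsilyloxy)-2,3-dihydro-4H-chromen-4-one | COc1c(O[Si](C(C)C)(C(C)C)C(C)C)c(CC=C(C)C)c2c(c1O[Si](C(C)C)(C(C)C)C(C)C)C(=O)[C@H](O[Si](C)(C)C)[C@@H](c1cc(O[Si](C)(C)C(C)(C)C)ccc1O[Si](C)(C)C(C)(C)C)O2
F7 | step 10 | 1-[2-{[2,5-bis(tert-butyldimethylsilyloxy)phenyl]methoxy}-5-methoxy-3-(3-methylbut-2-enyl)-4,6-bis(triisopropylsilyloxy)phenyl]ethan-1-ol (racemic) | COc1c(O[Si](C(C)C)(C(C)C)C(C)C)c(C(C)O)c(OCc2cc(O[Si](C)(C)C(C)(C)C)ccc2O[Si](C)(C)C(C)(C)C)c(CC=C(C)C)c1O[Si](C(C)C)(C(C)C)C(C)C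
F8 | step 10 | 1-[2-{[2,5-bis(tert-butyldimethylsilyloxy)phenyl]methoxy}-5-methoxy-3-(3-methylbut-2-enyl)-4,6-bis(triisopropylsilyloxy)phenyl]ethan-1-one | COc1c(O[Si](C(C)C)(C(C)C)C(C)C)c(C(C)=O)c(OCc2cc(O[Si](C)(C)C(C)(C)C)ccc2O[Si](C)(C)C(C)(C)C)c(CC=C(C)C)c1O[Si](C(C)C)(C(C)C)C(C)C
F9 | step 10 | 1-[2-{[2,5-bis(tert-butyldimethylsilyloxy)phenyl]methoxy}-5-methoxy-3-(3-methylbut-2-enyl)-4,6-bis(triisopropylsilyloxy)phenyl]-4,4,4-trifluorobutane-1,3-dione | COc1c(O[Si](C(C)C)(C(C)C)C(C)C)c(C(=O)CC(=O)C(F)(F)F)c(OCc2cc(O[Si](C)(C)C(C)(C)C)ccc2O[Si](C)(C)C(C)(C)C)c(CC=C(C)C)c1O[Si](C(C)C)(C(C)C)C(C)C
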